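The target is what I want from this flask, so I ask first what level it runs into.

| flask | starting material | partner | free catalyst | remark | time |
|---|---|---|---|---|---|
| Monday's | 0.20 M | 0.34 M | 0.74 mM | run made earlier |  |
| Wednesday's | 0.20 M | 0.75 M | 0.74 mM | run made earlier |  |
| Saturday's | 0.40 M | 0.50 M | 0.74 mM | run made earlier |  |
| flask | 0.20 M | 0.500 M | 0.74 mM |  | 6.0 min |

| run | time / min | starting material / % | target / % |
|---|---|---|---|
| Monday's | 0.833 | 1 | 38 |
| Monday's | 2.50 | 0 | 44 |
| Monday's | 5.00 | 0 | 39 |
| Monday's | 8.00 | 0 | 41 |
| Wednesday's | 2.00 | 3 | 47 |
| Wednesday's | 4.00 | 0 | 47 |
| Wednesday's | 5.00 | 3 | 46 |
| Wednesday's | 8.00 | 0 | 50 |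
| Saturday's | 2.00 | 0 | 23 |
| Saturday's | 4.00 | 2 | 33 |
| Saturday's | 5.00 | 0 | 29 |
| Saturday's | 8.00 | 1 | 28 |

(scatter of a reading: 2 percentage points)

* which holds at 6.0 min: what has brought the reaction to rest, or that it has not come to rest (it is still moving / the partner has run out first / all of the starting material has reacted / no working catalyst is left / forward and back rates have come level)
* part of the starting material gone at 6.0 min
* the target standing at 6.0 min, as a percentage of the starting material charged

- the reaction counts as stopped when no species that holds the starting material changes by six tenths of a point or more over the second half of the time

In Monday's run the target stands at 38 % of the charge by 0.833 min, a mean slope of 0.456 min⁻¹ from the start, and then lies flat within the scatter, while starting material reads 1 % and then 0 %. In this flask starting material is the limiting reagent, its 0.20 M standing below the partner's 0.500 M, so I expect the curve to end where starting material ends.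

That leaves the level. Saturday's run has this flask's partner and twice its starting material, and its target readings average 28.3 %. I assume that, with partner and catalyst held, the ratio of lost to target grows in step with the charge. Saturday's average, a reading with its scatter, then gives 0.157 M, the split charge: the charge of starting material that divides evenly between target and loss, the target's share on this assumption, partner and catalyst held, being split charge over split charge plus charge.

For this flask that gives a level of 44.1 %. Taking Monday's slope for this flask, I estimate that it is reached by about 0.966 min, earlier than 6.0 min, so I expect a flat curve at the asked time.

The forecast says all of the starting material has reacted, with 100 % gone (98.5 % to 100 %) and target 44 % (41 % to 47 %), by “Interpolating in log partner”. Its number comes from Monday's and Wednesday's runs, mine from Saturday's.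

The flask gives this end: all of the starting material has reacted, with 100 % gone and target 44.0 %, still 44.0 % after 60.0 min.

    partner + free catalyst ⇌ catalyst intermediate A (K = 6.10 L mol⁻¹, k = 111 L mol⁻¹ s⁻¹)
    catalyst intermediate B → free catalyst + target (k = 416 s⁻¹)
    2 starting material → homo dimer (k = 0.798 L mol⁻¹ s⁻¹)
    starting material + catalyst intermediate A → catalyst intermediate B (k = 240 L mol⁻¹ s⁻¹)

With 0.157 M, the split charge gives this flask 44.1 % target, and the flask holds 44.0 % beside 56.0 % homo dimer, counted as the starting material it holds, with starting material at 0 % and partner at 82 % of its own charge. The neighbour charged with 0.80 M of starting material, its other charges and time as in this flask, has 0.625 equiv of partner to starting material. The same split charge gives it 16.4 % target. That neighbour ends with starting material at 0 % and partner at 74 % of its own charge, and it holds 84.0 % homo dimer beside 16.0 % target.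

The numbers in the tables are calculated on assumed constants; the scatter is artificial.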